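## The problem

Compound 23 joins two 2-(2-phenylethyl)chromone units through an ether. O6' of a 6,7-dihydroxychromone is bonded to C5 of a 5,6,7,8-tetrahydrochromone whose carbocycle (C4a, C5, C6, C7, C8, C8a) carries an oxygen on every sp3 carbon. The four stereocentres are contiguous, (5S,6S,7R,8S): the aryloxy group at C5 and the hydroxyl at C8 are cis, and the hydroxyls at C6 and C7 are cis to each other and trans to both neighbours. Relative configuration can therefore be relayed: once C5 and C8 sit on one face, a C6=C7 alkene should be dihydroxylated from the other face. Nothing in the molecule fixes the absolute sense of the C5/C8 pair, so that must come from an external source or from a resolution. The C5–O(aryl) bond is the awkward one: C5 is secondary and flanked by C4a and C6, and substitution there would compete with ionisation (the cation is conjugated through C4a=C8a to O1) and with elimination. Loss of the phenol from C5 or of water from C8 leads towards an aromatic chromone, so strong acid, strong base (H8 is γ to the C4 carbonyl) and heat must be avoided late; both pyranone rings are also reducible and absorb UV light. The enabling feature is that C5 and C8 are the two carbons attached to the pyranone double bond C4a=C8a. Without C6 and C7 the ring is a 4-pyranone with a formyl group on C8a and an aryloxymethyl group on C4a, the keto tautomer of the dienol C8(OH)=C8a–C4a=C5H(OAr). A [4+2] addition to that dienol with both oxygens outward gives exactly the cis C5/C8 relation.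

## Retrosynthesis

**23 ⇒ 22 ⇒ 21 (O–benzyl bond; resolution).** The C7' phenol must stay masked through etherification at O6', acetal hydrolysis, irradiation, reductive desulfonylation and dihydroxylation. A benzyl ether survives all of these and leaves under neutral conditions, whereas an acyl or silyl group would migrate across the catechol and an acid-labile group would not survive the acetal hydrolysis. The key step has no reliable source of facial bias: chiral titanium alkoxide control of photoenol cycloadditions depends on a carbonyl-bearing dienophile, which a sulfonyl alkene is not. The plan therefore accepts a racemate and separates the enantiomers at 21, a stable single diastereomer, to give 22. The forward reactions must give a clean chromatographic separation of enantiomers and a hydrogenolysis that spares the allylic C5–O and C8–O bonds.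

**21 ⇒ 20 (C6–O and C7–O).** Both bonds are cut at once, back to the C6=C7 alkene of 20. Stepwise oxygenation through an epoxide would give a trans diol, while syn-dihydroxylation gives the cis diol directly. The allylic oxygens at C5 and C8 lie on one face of 20 and should direct the oxidant to the other. Two stereocentres are removed, and the forward step must be selective for the only isolated alkene and fast enough to outrun aromatisation of 20.

**20 ⇒ 19 (C6=C7 from two C–S bonds).** An unactivated two-carbon dienophile would not trap a short-lived dienol, and an alkyne would leave an activating group on the diene. The alkene is therefore traced to the vicinal bis-sulfone 19, whose sulfonyl groups activate the dienophile and then leave together by reductive elimination. The forward step must transfer electrons faster than base can expel sulfinate or aryloxide.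

**19 ⇒ 16 + 17 (C5–C6 and C7–C8; the key cut).** Cutting C4a–C5 or C4a=C8a instead turns the carbocycle into a chain but leaves the C5–O(aryl) bond to be made by substitution at a hindered secondary carbon. The cut chosen here removes the carbocycle and all four stereocentres at once. It leads to the achiral aldehyde 16, in which the ether oxygen already sits on a primary carbon, and to the commercial dienophile 17. The forward reaction must form the dienol of 16 by light-induced hydrogen transfer and add 17 across its termini with both oxygens outward.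

**16 ⇒ 15 ⇒ 9 + 14 (CH2–O bond).** The aldehyde is kept as its dimethyl acetal 15 until after the coupling, because a free formyl group next to a hydroxymethyl group would close to a lactol. Cutting the CH2–O bond divides the molecule into two halves of similar size, alcohol 9 and phenol 14, joined by a Mitsunobu etherification at an unhindered, non-stereogenic carbon. The alternative cut at the aryl–O bond would need a 6-halochromone and a metal-catalysed coupling for no gain.

**9 ⇒ 8 ⇒ 3 + 5 (pyranone ring; C3–C4 and O1–C2), 3 ⇒ 1, 5 ⇒ 4.** A CH2O substituent cannot be carried through pyranone formation, because before the ring is formed it is β to a ketone and would be eliminated. The carbon therefore enters as the ester of 8 and is reduced afterwards. Ester 8 is cut into the acylketene precursor 3 and the enamino ester 5. The amine of 5 makes the ring close on C2 and not on the ester carbonyl, which the free keto ester 4 could allow. Dioxinone 3 comes from 1 by benzylation at the methyl group, and 5 from 4 by condensation with a secondary amine.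

**14 ⇒ 12 ⇒ 11 ⇒ 10 (chromone C2–C3 and O1–C2).** The phenethylchromone is made by a Baker–Venkataraman sequence from acetophenone 10. The most acidic phenol (para to the acetyl group, the future O7') is benzylated first to give 11, and both remaining phenols are acylated to give 12. After the rearrangement, acid closes the ring and frees the O6' phenol of 14.

## Roads not taken

Alternative 1: The cut is the C4a–C5 bond, with C5–C8 and their oxygens taken from D-mannose A1 (sugar C1–C4) and C4a/C8a from sugar C6/C5. In the forward direction the enopyranoside A2 undergoes a Ferrier carbocyclization with catalytic Hg(OCOCF3)2 (divalent mercury) in aqueous acetone: oxymercuration opens the pyranoside and the resulting enolate closes on the former anomeric carbon, giving hydroxy ketone A3. Its merit is real and is where it beats the chosen plan: the configurations at C6, C7 and C8 come from the sugar and C5 from a well-behaved aldol closure, so no resolution is needed, and the key step has long precedent. Its weak points are downstream. A3 is a β-hydroxy ketone that dehydrates easily, the pyranone has still to be grown on its carbonyl, and the aryl ether has to be made by substitution at the hindered C5 carbinol, the very bond that ionises or eliminates. Three benzyl ethers must be carried and removed, and the linear sequence would be clearly longer than ten steps. Against the certainty of configuration, the chosen plan sets a C5–O bond that is never made at a secondary carbon, a convergent assembly and a shorter route, at the price of one unprecedented step and the loss of half the material in a resolution.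

Alternative 2: The cut is the C4a=C8a double bond, with the oxygenated chain C5–C8 drawn from D-galactose A4. The forward key step is a ring-closing metathesis of diene A5, between its vinyl group (C4a) and its 1-methoxyvinyl group (C8a), with Mo(N-2,6-iPr2C6H3)(CHCMe2Ph)[OCMe(CF3)2]2 (hexavalent molybdenum) or the second-generation Grubbs catalyst RuCl2(H2IMes)(PCy3)(=CHPh), giving the cyclic methyl enol ether A6. This road is better than the chosen one in two respects: the absolute configuration is secure, and A6 holds C8a at the enol-ether level, ready for annulation with the same acylketene that 3 delivers, with each oxygen separately protected. Its weak points are the long preparation of A5 from the sugar, the air-sensitive molybdenum catalyst (or high ruthenium loading) that 1,1-disubstituted enol ethers demand, and again an aryl ether made late by substitution at C5 after removal of the 4-methoxybenzyl group. The chosen plan sets its shorter, convergent sequence and the early, trivial ether formation against this, and concedes that its own stereochemical outcome is less assured.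

Alternative 3: The cut lies in the aromatic chromone, at C4a'–C4' and C4'–C3'. Aryl iodide A7, already carrying the tetrahydrochromone ether, is coupled with carbon monoxide and 4-phenylbut-1-yne A8 under PdCl2(PPh3)2 (divalent palladium precatalyst) and triethylamine to give the aryl alkynyl ketone A9. Removal of the methoxymethyl group and 6-endo cyclisation would then complete the second pyranone. The carbonylative alkynylation is well precedented, which the key step of the chosen plan is not, and the road allows late variation of the C2' side chain. For this target it moves the difficulty without solving it: A7 presupposes an enantiopure tetrahydrochromone and its C5–O(aryl) bond, and the end game adds a palladium step on a substrate with allylic C–O bonds and four different protecting groups to remove. The chosen plan brings the aromatic chromone in as the preformed phenol 14, made in three steps, and spends its risk on the carbocycle, where the real problem lies.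

Key step: step 10

Remark: compounds 19, 20 and 21 are racemates; their names and SMILES show the enantiomer that leads to 23.
Remark: 19 is written as the trans-disulfone with the C6 sulfonyl group anti to the aryloxy group; the other trans-disulfone, should it form, gives the same 20 in step 11.

## Steps

Step 1
Reactants: 1 2,2,6-trimethyl-4H-1,3-dioxin-4-one
Product: 3 2,2-dimethyl-6-(2-phenylethyl)-4H-1,3-dioxin-4-one, via lithium dienolate 2 (not isolated)
Conditions: LiN(iPr)2, THF, −78 °C; BnBr, DMPU, −78 → −20 °C
Reagents that add atoms: benzyl bromide, BrCc1ccccc1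
Why: LiN(iPr)2 removes a proton from the 6-methyl group to give the cross-conjugated dienolate 2, and the reactive benzylic bromide alkylates its terminal (γ) carbon; vinylogous enolate alkylation of a dioxinone.

Step 2
Reactants: 4 methyl 4,4-dimethoxy-3-oxobutanoate
Product: 5 methyl (2E)-4,4-dimethoxy-3-(pyrrolidin-1-yl)but-2-enoate
Conditions: pyrrolidine, PhMe, 4 Å molecular sieves, 20 → 60 °C
Reagents that add atoms: pyrrolidine, C1CCNC1
Why: Enamine formation: the secondary amine condenses with the ketone carbonyl, the most electrophilic one, and the product is stabilised as a vinylogous carbamate; its double-bond geometry is of no consequence for step 3.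

Step 3
Reactants: 3 2,2-dimethyl-6-(2-phenylethyl)-4H-1,3-dioxin-4-one; 5 methyl (2E)-4,4-dimethoxy-3-(pyrrolidin-1-yl)but-2-enoate
Product: 8 methyl 2-(dimethoxymethyl)-4-oxo-6-(2-phenylethyl)-4H-pyran-3-carboxylate, via acylketene 6 (not isolated), via C-acylated enaminone 7 (not isolated)
Conditions: PhMe, 110 °C (3 in excess); then AcOH, 60 °C
Reagents that add atoms: none
Why: Thermal retro-[4+2] of 3 releases acylketene 6, which acylates the nucleophilic α-carbon of 5 to give 7; the enol oxygen of the phenethyl ketone then displaces pyrrolidine at the amine-bearing carbon, so the ring closes on C2 and not on the ester carbonyl. This is the acylketene–enamine annulation to a 4-pyranone.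

Step 4
Reactants: 8 methyl 2-(dimethoxymethyl)-4-oxo-6-(2-phenylethyl)-4H-pyran-3-carboxylate
Product: 9 2-(dimethoxymethyl)-3-(hydroxymethyl)-6-(2-phenylethyl)-4H-pyran-4-one
Conditions: iBu2AlH (2.5 equiv), CH2Cl2, −78 °C; aq. KNaC4H4O6 work-up
Reagents that add atoms: none
Why: iBu2AlH reduces α,β-unsaturated esters by 1,2-addition to the allylic alcohol; the ring carbonyl is a doubly vinylogous ester and the least electrophilic carbonyl present, and the acetal is inert at −78 °C. The neutral tartrate work-up avoids closure of the hydroxy acetal to a cyclic acetal.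

Step 5
Reactants: 10 1-(2,4,5-trihydroxyphenyl)ethanone
Product: 11 1-[4-(benzyloxy)-2,5-dihydroxyphenyl]ethanone
Conditions: BnBr (1.0 equiv), NaHCO3, DMF, 40 °C, under argon
Reagents that add atoms: benzyl bromide, BrCc1ccccc1
Why: Regioselective Williamson etherification: the 4-hydroxyl, para to the acetyl group, is the most acidic phenol, the 2-hydroxyl is chelated to the carbonyl and the 5-hydroxyl is not activated, so one equivalent of halide with a weak base should give the 4-benzyl ether.

Step 6
Reactants: 11 1-[4-(benzyloxy)-2,5-dihydroxyphenyl]ethanone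
Product: 12 2-acetyl-5-(benzyloxy)-1,4-phenylene bis(3-phenylpropanoate)
Conditions: 3-phenylpropanoyl chloride (2.4 equiv), pyridine, DMAP (cat.), CH2Cl2, 0 → 20 °C
Reagents that add atoms: 3-phenylpropanoyl chloride, O=C(Cl)CCc1ccccc1
Why: DMAP-catalysed esterification of both remaining phenols; the ester ortho to the acetyl group is the one needed for the rearrangement, and the other serves as a temporary protecting group.

Step 7
Reactants: 12 2-acetyl-5-(benzyloxy)-1,4-phenylene bis(3-phenylpropanoate)
Product: 14 7-(benzyloxy)-6-hydroxy-2-(2-phenylethyl)-4H-chromen-4-one, via diketone 13 (not isolated)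
Conditions: NaH, THF, 65 °C; then conc. HCl, MeOH, 65 °C
Reagents that add atoms: none
Why: Baker–Venkataraman rearrangement: the ketone enolate attacks the neighbouring aryl ester intramolecularly to give 1,3-diketone 13. Acid then closes the pyranone ring by cyclodehydration and methanolyses the remaining aryl ester, which frees the C6 phenol while the benzyl ether stays.

Step 8
Reactants: 9 2-(dimethoxymethyl)-3-(hydroxymethyl)-6-(2-phenylethyl)-4H-pyran-4-one; 14 7-(benzyloxy)-6-hydroxy-2-(2-phenylethyl)-4H-chromen-4-one
Product: 15 7-(benzyloxy)-6-{[2-(dimethoxymethyl)-4-oxo-6-(2-phenylethyl)-4H-pyran-3-yl]methoxy}-2-(2-phenylethyl)-4H-chromen-4-one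
Conditions: PPh3, DIAD, THF, 0 → 20 °C
Reagents that add atoms: none
Why: Mitsunobu etherification of a primary, allylic-type alcohol with a phenol; the carbon attacked is unhindered and not stereogenic, and the aldehyde is masked so that no lactol can form.

Step 9
Reactants: 15 7-(benzyloxy)-6-{[2-(dimethoxymethyl)-4-oxo-6-(2-phenylethyl)-4H-pyran-3-yl]methoxy}-2-(2-phenylethyl)-4H-chromen-4-one
Product: 16 3-({[7-(benzyloxy)-4-oxo-2-(2-phenylethyl)-4H-chromen-6-yl]oxy}methyl)-4-oxo-6-(2-phenylethyl)-4H-pyran-2-carbaldehyde
Conditions: CF3CO2H/H2O, CH2Cl2, 0 → 20 °C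
Reagents that add atoms: water, O
Why: Acid-catalysed hydrolysis of a dimethyl acetal; the acetal carbon bears the electron-poor pyranone, so aqueous CF3CO2H is used, and aryl benzyl and aryl alkyl ethers persist under these conditions.

Step 10
Reactants: 16 3-({[7-(benzyloxy)-4-oxo-2-(2-phenylethyl)-4H-chromen-6-yl]oxy}methyl)-4-oxo-6-(2-phenylethyl)-4H-pyran-2-carbaldehyde; 17 (E)-1,2-bis(phenylsulfonyl)ethene
Product: 19 rac-(5S,6R,7R,8R)-5-{[7-(benzyloxy)-4-oxo-2-(2-phenylethyl)-4H-chromen-6-yl]oxy}-8-hydroxy-2-(2-phenylethyl)-6,7-bis(phenylsulfonyl)-5,6,7,8-tetrahydro-4H-chromen-4-one, via dienol 18 (not isolated)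
Conditions: hν (365 nm), 17 (3 equiv), degassed CH2Cl2, 20 °C
Reagents that add atoms: none
Why: Proposed new method: light of 365 nm excites the n,π* state of the formyl group of 16, and after intersystem crossing the triplet carbonyl oxygen abstracts, through a six-membered transition state, one hydrogen of the aryloxy-substituted methylene group (a weak C–H bond, allylic and next to oxygen), and the 1,4-biradical relaxes to the ground-state dienol 18, C8(OH)=C8a–C4a=C5H(OAr) in chromone numbering. The closest known reaction type is the photoenolization/Diels–Alder reaction of ortho-alkyl benzaldehydes and aryl ketones, in which hydroxy-ortho-quinodimethanes are trapped by electron-poor alkenes; here the double bond that lends its two carbons is C2=C3 of a 4-pyranone, which costs less resonance energy than a benzene ring. The six-membered carbocycle closes by an intermolecular [4+2] cycloaddition of 18 with 17, suprafacial on both partners, which forms C5–C6 and C7–C8 and restores the pyranone. C5 and C8 come out cis because only the dienol with hydroxyl and aryloxy group both outward is reactive: an inward hydroxyl returns the hydrogen by a thermal 1,5-shift, and an inward aryloxy group would clash with the other terminus. C6 and C7 come out trans because the E geometry of 17 is kept; which sulfonyl group lies syn to the C5 and C8 substituents does not matter, since both centres are erased in step 11. The step needs site-selective hydrogen transfer, secured by the fixed ortho arrangement of the formyl and CH2OAr groups and by the weakness of that C–H bond, and a dienophile fast enough to outrun reversion of 18, secured by the two sulfonyl groups. No element in 16 or 17 distinguishes the two faces of 18, so 19 forms as the racemate and the enantiomers are separated in step 13.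

Step 11
Reactants: 19 rac-(5S,6R,7R,8R)-5-{[7-(benzyloxy)-4-oxo-2-(2-phenylethyl)-4H-chromen-6-yl]oxy}-8-hydroxy-2-(2-phenylethyl)-6,7-bis(phenylsulfonyl)-5,6,7,8-tetrahydro-4H-chromen-4-one
Product: 20 rac-(5R,8S)-5-{[7-(benzyloxy)-4-oxo-2-(2-phenylethyl)-4H-chromen-6-yl]oxy}-8-hydroxy-2-(2-phenylethyl)-5,8-dihydro-4H-chromen-4-one
Conditions: Na(Hg) (6%), NaH2PO4, THF/MeOH, −20 °C
Reagents that add atoms: none
Why: Reductive elimination of a vicinal bis-sulfone by electron transfer from sodium amalgam, the usual unmasking of 17 as an acetylene equivalent: loss of the first sulfinate leaves a β-sulfonyl radical or anion that expels the second and gives the C6=C7 alkene. The phosphate buffer and low temperature suppress base-induced loss of sulfinate or aryloxide, and C5 and C8 are untouched (only their descriptors change).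

Step 12
Reactants: 20 rac-(5R,8S)-5-{[7-(benzyloxy)-4-oxo-2-(2-phenylethyl)-4H-chromen-6-yl]oxy}-8-hydroxy-2-(2-phenylethyl)-5,8-dihydro-4H-chromen-4-one
Product: 21 rac-(5S,6S,7R,8S)-5-{[7-(benzyloxy)-4-oxo-2-(2-phenylethyl)-4H-chromen-6-yl]oxy}-6,7,8-trihydroxy-2-(2-phenylethyl)-5,6,7,8-tetrahydro-4H-chromen-4-one
Conditions: OsO4 (cat.), NMO, acetone/H2O, 0 → 20 °C, used directly after step 11
Reagents that add atoms: osmium tetroxide, O=[Os](=O)(=O)=O; N-methylmorpholine N-oxide, C[N+]1([O-])CCOCC1; water, O
Why: Catalytic syn-dihydroxylation of the only isolated alkene; OsO4 adds to the face opposite the two allylic oxygen substituents at C5 and C8, which lie on the same face, so both new hydroxyls come out cis to each other and trans to their neighbours. The pyranone double bonds are too electron-poor to compete.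

Step 13
Reactants: 21 rac-(5S,6S,7R,8S)-5-{[7-(benzyloxy)-4-oxo-2-(2-phenylethyl)-4H-chromen-6-yl]oxy}-6,7,8-trihydroxy-2-(2-phenylethyl)-5,6,7,8-tetrahydro-4H-chromen-4-one
Product: 22 (5S,6S,7R,8S)-5-{[7-(benzyloxy)-4-oxo-2-(2-phenylethyl)-4H-chromen-6-yl]oxy}-6,7,8-trihydroxy-2-(2-phenylethyl)-5,6,7,8-tetrahydro-4H-chromen-4-one
Conditions: preparative HPLC, amylose tris(3,5-dimethylphenylcarbamate) on silica, hexane/EtOH
Reagents that add atoms: none
Why: Resolution of a racemate by chromatography on a polysaccharide-carbamate chiral stationary phase; 21 is a rigid, aromatic, hydrogen-bond-donating single diastereomer, the kind of solute such phases separate well. The configuration of the collected enantiomer would be assigned by anomalous-dispersion X-ray analysis or by comparing the derived 23 with the natural product.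

Step 14
Reactants: 22 (5S,6S,7R,8S)-5-{[7-(benzyloxy)-4-oxo-2-(2-phenylethyl)-4H-chromen-6-yl]oxy}-6,7,8-trihydroxy-2-(2-phenylethyl)-5,6,7,8-tetrahydro-4H-chromen-4-one
Product: 23 (5S,6S,7R,8S)-6,7,8-trihydroxy-5-{[7-hydroxy-4-oxo-2-(2-phenylethyl)-4H-chromen-6-yl]oxy}-2-(2-phenylethyl)-5,6,7,8-tetrahydro-4H-chromen-4-one
Conditions: H2 (1 atm), Pd/C, EtOAc, 20 °C
Reagents that add atoms: none
Why: Hydrogenolysis of an aryl benzyl ether, the fastest hydrogenolysis available in the molecule; the tetrasubstituted, electron-poor C4a=C8a bond should keep the allylic C5–O and C8–O bonds away from the metal, and the trisubstituted pyranone double bonds are reduced much more slowly.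

## Compound list

1 | 2,2,6-trimethyl-4H-1,3-dioxin-4-one | CC1=CC(=O)OC(C)(C)O1 | starting material
2 | lithium 2,2-dimethyl-6-methylidene-6H-1,3-dioxin-4-olate | [Li+].[O-]C1=CC(=C)OC(C)(C)O1 | intermediate (not isolated)
3 | 2,2-dimethyl-6-(2-phenylethyl)-4H-1,3-dioxin-4-one | CC1(C)OC(=O)C=C(CCc2ccccc2)O1 | intermediate
4 | methyl 4,4-dimethoxy-3-oxobutanoate | COC(=O)CC(=O)C(OC)OC | starting material
5 | methyl (2E)-4,4-dimethoxy-3-(pyrrolidin-1-yl)but-2-enoate | COC(=O)/C=C(/N1CCCC1)C(OC)OC | intermediate
6 | 5-phenylpent-1-ene-1,3-dione (acylketene) | O=C=CC(=O)CCc1ccccc1 | intermediate (not isolated)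
7 | methyl 2-[2,2-dimethoxy-1-(pyrrolidin-1-yl)ethylidene]-3,5-dioxo-7-phenylheptanoate | COC(=O)C(C(=O)CC(=O)CCc1ccccc1)=C(C(OC)OC)N1CCCC1 | intermediate (not isolated)
8 | methyl 2-(dimethoxymethyl)-4-oxo-6-(2-phenylethyl)-4H-pyran-3-carboxylate | COC(=O)c1c(C(OC)OC)oc(CCc2ccccc2)cc1=O | intermediate
9 | 2-(dimethoxymethyl)-3-(hydroxymethyl)-6-(2-phenylethyl)-4H-pyran-4-one | COC(OC)c1oc(CCc2ccccc2)cc(=O)c1CO | intermediate
10 | 1-(2,4,5-trihydroxyphenyl)ethanone | CC(=O)c1cc(O)c(O)cc1O | starting material
11 | 1-[4-(benzyloxy)-2,5-dihydroxyphenyl]ethanone | CC(=O)c1cc(O)c(OCc2ccccc2)cc1O | intermediate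
12 | 2-acetyl-5-(benzyloxy)-1,4-phenylene bis(3-phenylpropanoate) | CC(=O)c1cc(OC(=O)CCc2ccccc2)c(OCc2ccccc2)cc1OC(=O)CCc1ccccc1 | intermediate
13 | 2-(benzyloxy)-4-hydroxy-5-(3-oxo-5-phenylpentanoyl)phenyl 3-phenylpropanoate | O=C(CCc1ccccc1)CC(=O)c1cc(OC(=O)CCc2ccccc2)c(OCc2ccccc2)cc1O | intermediate (not isolated)
14 | 7-(benzyloxy)-6-hydroxy-2-(2-phenylethyl)-4H-chromen-4-one | O=c1cc(CCc2ccccc2)oc2cc(OCc3ccccc3)c(O)cc12 | intermediate
15 | 7-(benzyloxy)-6-{[2-(dimethoxymethyl)-4-oxo-6-(2-phenylethyl)-4H-pyran-3-yl]methoxy}-2-(2-phenylethyl)-4H-chromen-4-one | COC(OC)c1oc(CCc2ccccc2)cc(=O)c1COc1cc2c(=O)cc(CCc3ccccc3)oc2cc1OCc1ccccc1 | intermediate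
16 | 3-({[7-(benzyloxy)-4-oxo-2-(2-phenylethyl)-4H-chromen-6-yl]oxy}methyl)-4-oxo-6-(2-phenylethyl)-4H-pyran-2-carbaldehyde | O=Cc1oc(CCc2ccccc2)cc(=O)c1COc1cc2c(=O)cc(CCc3ccccc3)oc2cc1OCc1ccccc1 | intermediate
17 | (E)-1,2-bis(phenylsulfonyl)ethene | O=S(=O)(/C=C/S(=O)(=O)c1ccccc1)c1ccccc1 | starting material
18 | (2Z,3Z)-3-({[7-(benzyloxy)-4-oxo-2-(2-phenylethyl)-4H-chromen-6-yl]oxy}methylidene)-2-(hydroxymethylidene)-6-(2-phenylethyl)-2,3-dihydro-4H-pyran-4-one (hydroxyl and aryloxy group both outward) | O/C=C1/C(=C/Oc2cc3c(=O)cc(CCc4ccccc4)oc3cc2OCc2ccccc2)C(=O)C=C(CCc2ccccc2)O1 | intermediate (not isolated)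
19 | rac-(5S,6R,7R,8R)-5-{[7-(benzyloxy)-4-oxo-2-(2-phenylethyl)-4H-chromen-6-yl]oxy}-8-hydroxy-2-(2-phenylethyl)-6,7-bis(phenylsulfonyl)-5,6,7,8-tetrahydro-4H-chromen-4-one (racemate; 5-aryloxy and 8-hydroxyl cis, sulfonyl groups trans) | O=c1cc(CCc2ccccc2)oc2c1[C@H](Oc1cc3c(=O)cc(CCc4ccccc4)oc3cc1OCc1ccccc1)[C@@H](S(=O)(=O)c1ccccc1)[C@H](S(=O)(=O)c1ccccc1)[C@@H]2O | intermediate
20 | rac-(5R,8S)-5-{[7-(benzyloxy)-4-oxo-2-(2-phenylethyl)-4H-chromen-6-yl]oxy}-8-hydroxy-2-(2-phenylethyl)-5,8-dihydro-4H-chromen-4-one (racemate; cis) | O=c1cc(CCc2ccccc2)oc2c1[C@H](Oc1cc3c(=O)cc(CCc4ccccc4)oc3cc1OCc1ccccc1)C=C[C@@H]2O | intermediate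
21 | rac-(5S,6S,7R,8S)-5-{[7-(benzyloxy)-4-oxo-2-(2-phenylethyl)-4H-chromen-6-yl]oxy}-6,7,8-trihydroxy-2-(2-phenylethyl)-5,6,7,8-tetrahydro-4H-chromen-4-one (racemate) | O=c1cc(CCc2ccccc2)oc2c1[C@H](Oc1cc3c(=O)cc(CCc4ccccc4)oc3cc1OCc1ccccc1)[C@@H](O)[C@@H](O)[C@@H]2O | intermediate
22 | (5S,6S,7R,8S)-5-{[7-(benzyloxy)-4-oxo-2-(2-phenylethyl)-4H-chromen-6-yl]oxy}-6,7,8-trihydroxy-2-(2-phenylethyl)-5,6,7,8-tetrahydro-4H-chromen-4-one (single enantiomer) | O=c1cc(CCc2ccccc2)oc2c1[C@H](Oc1cc3c(=O)cc(CCc4ccccc4)oc3cc1OCc1ccccc1)[C@@H](O)[C@@H](O)[C@@H]2O | intermediate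
23 | (5S,6S,7R,8S)-6,7,8-trihydroxy-5-{[7-hydroxy-4-oxo-2-(2-phenylethyl)-4H-chromen-6-yl]oxy}-2-(2-phenylethyl)-5,6,7,8-tetrahydro-4H-chromen-4-one | O=c1cc(CCc2ccccc2)oc2c1[C@H](Oc1cc3c(=O)cc(CCc4ccccc4)oc3cc1O)[C@@H](O)[C@@H](O)[C@@H]2O | target

## Step count and least certain steps

Total: 14 steps (13 chemical transformations and one resolution). Longest linear sequence: 10 steps (steps 1, 3, 4, 8, 9, 10, 11, 12, 13, 14 from 1; the arm from 10 is equally long).

**Step 10 (key step, new method).** The most likely failure is inefficient trapping. The dienol may revert to the aldehyde faster than it adds 17, the chromone chromophore may take part of the light, and 17 may be photoisomerised or drawn into [2+2] or Paternò–Büchi side reactions. Poor discrimination between outward and inward placement of the aryloxy group would erode the cis C5/C8 relation.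
Fallback, with known reaction types and without light: it sets out from 16 and returns at 19. The enal unit of 16 (formyl group, C2=C3, γ-CH2OAr) would be converted by silyl triflate and a hindered amine (tBuMe2SiOSO2CF3, iPr2NEt, CH2Cl2, −78 → 0 °C), by γ-deprotonation of the silyl-activated aldehyde, into (2Z,3Z)-3-({[7-(benzyloxy)-4-oxo-2-(2-phenylethyl)-4H-chromen-6-yl]oxy}methylidene)-2-{[(tert-butyldimethylsilyl)oxy]methylidene}-6-(2-phenylethyl)-2,3-dihydro-4H-pyran-4-one F1. This is the usual way from enals to 1-silyloxydienes. F1 would be generated in the presence of 17 and undergo a thermal Diels–Alder reaction to the silyl ether of the adduct, rac-(5S,6R,7R,8R)-5-{[7-(benzyloxy)-4-oxo-2-(2-phenylethyl)-4H-chromen-6-yl]oxy}-8-[(tert-butyldimethylsilyl)oxy]-2-(2-phenylethyl)-6,7-bis(phenylsulfonyl)-5,6,7,8-tetrahydro-4H-chromen-4-one F2. Desilylation with HF·pyridine would give 19.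

**Step 3 (annulation).** The liberated pyrrolidine may capture the acylketene before cyclisation is complete, the acylketene may dimerise, or the open intermediate may close onto the ester carbonyl and give a 2-pyranone.
Fallback: it sets out from 4 and returns at 8. The magnesium enolate of 4 (Mg(OEt)2, THF) would be C-acylated with 5-phenylpent-2-ynoyl chloride F3 (from the corresponding acid and oxalyl chloride) to give methyl 2-(2,2-dimethoxyacetyl)-3-oxo-7-phenylhept-4-ynoate F4. Its enol oxygen would add to the ynone in a 6-endo oxa-Michael cyclisation (catalytic Et3N, CH2Cl2) to give 8; this closure can only form the 4-pyranone.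

**Step 4 (ester reduction).** Hydride may be delivered to the pyranone (at the ring carbonyl or at C2, which is activated by both carbonyls) instead of the ester, because the aluminium reagent binds the more basic ring oxygen first. The hydroxy acetal may also cyclise during work-up.
Fallback: it sets out from 8 and returns at 9, and replaces the nucleophilic hydride by an electrophilic one acting on the acid. Neutral ester cleavage with Me3SnOH (1,2-dichloroethane, 80 °C) would give 2-(dimethoxymethyl)-4-oxo-6-(2-phenylethyl)-4H-pyran-3-carboxylic acid F5, and BH3·SMe2 (THF, 0 °C) reduces a carboxylic acid faster than any other carbonyl group present, giving 9.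

**Step 11 (reductive desulfonylation).** The methoxide formed at the amalgam surface may cause loss of sulfinate to a vinyl sulfone, or loss of aryloxide from C5, followed by aromatisation. Electron transfer to the pyranone carbonyls may compete, and the product diene 20 may aromatise if kept.
Fallback: it sets out from 16 and returns at 20, and replaces dissolving-metal reduction by a neutral radical chain. The key step would be run with (E)-1-nitro-2-(phenylsulfonyl)ethene F6, which would first have to be prepared, and should give rac-5-{[7-(benzyloxy)-4-oxo-2-(2-phenylethyl)-4H-chromen-6-yl]oxy}-8-hydroxy-7-nitro-2-(2-phenylethyl)-6-(phenylsulfonyl)-5,6,7,8-tetrahydro-4H-chromen-4-one F7 (5,8-cis; 6,7-trans; nitro group next to the carbinol carbon). Bu3SnH with AIBN (PhMe, 80 °C) would remove the nitro group as a radical, and β-scission of the sulfonyl radical would then give 20.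

## Further compounds

F1 | step 10 | (2Z,3Z)-3-({[7-(benzyloxy)-4-oxo-2-(2-phenylethyl)-4H-chromen-6-yl]oxy}methylidene)-2-{[(tert-butyldimethylsilyl)oxy]methylidene}-6-(2-phenylethyl)-2,3-dihydro-4H-pyran-4-one | CC(C)(C)[Si](C)(C)O/C=C1/C(=C/Oc2cc3c(=O)cc(CCc4ccccc4)oc3cc2OCc2ccccc2)C(=O)C=C(CCc2ccccc2)O1
F2 | step 10 | rac-(5S,6R,7R,8R)-5-{[7-(benzyloxy)-4-oxo-2-(2-phenylethyl)-4H-chromen-6-yl]oxy}-8-[(tert-butyldimethylsilyl)oxy]-2-(2-phenylethyl)-6,7-bis(phenylsulfonyl)-5,6,7,8-tetrahydro-4H-chromen-4-one | O=c1cc(CCc2ccccc2)oc2c1[C@H](Oc1cc3c(=O)cc(CCc4ccccc4)oc3cc1OCc1ccccc1)[C@@H](S(=O)(=O)c1ccccc1)[C@H](S(=O)(=O)c1ccccc1)[C@@H]2O[Si](C)(C)C(C)(C)C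
F3 | step 3 | 5-phenylpent-2-ynoyl chloride | O=C(Cl)C#CCCc1ccccc1
F4 | step 3 | methyl 2-(2,2-dimethoxyacetyl)-3-oxo-7-phenylhept-4-ynoate | COC(=O)C(C(=O)C#CCCc1ccccc1)C(=O)C(OC)OC
F5 | step 4 | 2-(dimethoxymethyl)-4-oxo-6-(2-phenylethyl)-4H-pyran-3-carboxylic acid | COC(OC)c1oc(CCc2ccccc2)cc(=O)c1C(=O)O
F6 | step 11 | (E)-1-nitro-2-(phenylsulfonyl)ethene | O=[N+]([O-])/C=C/S(=O)(=O)c1ccccc1
F7 | step 11 | rac-5-{[7-(benzyloxy)-4-oxo-2-(2-phenylethyl)-4H-chromen-6-yl]oxy}-8-hydroxy-7-nitro-2-(2-phenylethyl)-6-(phenylsulfonyl)-5,6,7,8-tetrahydro-4H-chromen-4-one (5,8-cis; 6,7-trans) | O=c1cc(CCc2ccccc2)oc2c1[C@H](Oc1cc3c(=O)cc(CCc4ccccc4)oc3cc1OCc1ccccc1)[C@@H](S(=O)(=O)c1ccccc1)[C@H]([N+](=O)[O-])[C@@H]2O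
A1 | alternative 1 | D-mannose (pyranose form) | OC[C@H]1OC(O)[C@@H](O)[C@@H](O)[C@@H]1O
A2 | alternative 1 | methyl 2,3,4-tri-O-benzyl-6-deoxy-α-D-lyxo-hex-5-enopyranoside | C=C1O[C@H](OC)[C@@H](OCc2ccccc2)[C@@H](OCc2ccccc2)[C@@H]1OCc1ccccc1
A3 | alternative 1 | 2,3,4-tris(benzyloxy)-5-hydroxycyclohexanone (hydroxyl trans to the 3-benzyloxy group) | O=C1C[C@H](O)[C@@H](OCc2ccccc2)[C@@H](OCc2ccccc2)[C@@H]1OCc1ccccc1
A4 | alternative 2 | D-galactose (pyranose form) | OC[C@H]1OC(O)[C@H](O)[C@@H](O)[C@H]1O
A5 | alternative 2 | acyclic diene with vinyl and 1-methoxyvinyl termini, C5 O-(4-methoxybenzyl), C6/C7 acetonide, C8 O-benzyl | C=C[C@H](OCc1ccc(OC)cc1)[C@@H](OC1(C)C)[C@@H](O1)[C@H](OCc1ccccc1)C(=C)OC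
A6 | alternative 2 | 1-methoxycyclohexene with C5 O-(4-methoxybenzyl), C6/C7 acetonide, C8 O-benzyl | COC1=C[C@H](OCc2ccc(OC)cc2)[C@@H](OC2(C)C)[C@@H](O2)[C@@H]1OCc1ccccc1
A7 | alternative 3 | aryl iodide with the protected tetrahydrochromone ether in place | O=c1cc(CCc2ccccc2)oc2c1[C@H](Oc1cc(I)c(OCOC)cc1OCc1ccccc1)[C@@H](OC1(C)C)[C@@H](O1)[C@@H]2O[Si](C)(C)C(C)(C)C
A8 | alternative 3 | 4-phenylbut-1-yne | C#CCCc1ccccc1
A9 | alternative 3 | aryl 5-phenylpent-2-ynoyl ketone with the protected tetrahydrochromone ether in place | O=c1cc(CCc2ccccc2)oc2c1[C@H](Oc1cc(C(=O)C#CCCc3ccccc3)c(OCOC)cc1OCc1ccccc1)[C@@H](OC1(C)C)[C@@H](O1)[C@@H]2O[Si](C)(C)C(C)(C)C
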